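## The problem

3,3′-Digalloylprocyanidin B2 (35) consists of two (−)-epicatechin 3-O-gallate units joined only by the single bond from C4 of the upper unit (β face) to C8 of the lower unit, so the central task is one carbon, C4, that carries ring A, ring D and, through C3–C2, ring B, and whose link must reach lower-unit C8 and not C6. There are five stereocentres: lower-unit C2 and C3 (2R,3R, cis) and upper-unit C2, C3 and C4 (2R,3R,4R; 2,3-cis, 3,4-trans). Ring D insulates the two sets, so the lower unit cannot be relied on to steer the upper one. Within the upper unit, C4 is the only centre placed to direct C3, and C2 can be tied to C3 by a stereospecific ring closure. The fourteen phenolic hydroxyls sit in catechol, pyrogallol and phloroglucinol arrays that oxidise readily and must stay masked until a last, neutral step. The two gallate esters are base-labile, and the C4–C8 bond is acid-labile because it ionises to a C4 cation stabilised by ring A. The enabling feature is ring A of the upper unit, which bears oxygen on C5, C7 and C8a and a single carbon substituent, C4, on C4a, flanked by two of the oxygenated carbons and para to the third. A siloxyalkyne that already carries C4 and a 3-alkoxycyclobutenone assemble exactly this pattern, so C4 can be set on an open chain and ring A grown onto it afterwards.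

## Retrosynthesis

**Esters and benzyl ethers.** Target 35 is traced back to the fully benzylated digallate 34, and 34 to diol 32 plus two equivalents of acid 33, by cutting fourteen O–benzyl bonds and the two ester C–O bonds. The esters are the most base-sensitive bonds in the molecule and would not survive the organolithium and hydroxide steps needed earlier, so they are made late. Diol 32 has only the two secondary hydroxyls free, which makes the forward double acylation unambiguous. The final hydrogenolysis is neutral and spares the interflavan bond.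

**Ring C (O1–C2).** Diol 32 comes from triol 31 by benzylation of the C5 phenol. Triol 31 is opened at O1–C2 to cis-epoxide 28, which comes from Z-alkene 27. Cutting C4–C8 instead would mean cation chemistry at C4 with C6/C8 and oligomer problems; cutting C4–C4a would leave C4 to substrate control alone. The chosen cut makes C2 and C3 the outcome of one stereospecific event: anti opening of a cis-epoxide at the benzylic carbon by a ring A phenol. This is 6-endo, because charge develops at C2 next to the 3,4-dialkoxyphenyl ring. The precursor has C4 as its only upper-unit stereocentre. The forward step must deliver oxygen to the alkene face that places C3–O trans to ring D.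

**Ring A (C4a–C8a and C5–C6).** Silyl ether 27 is the protected form of phenol 26, and 26 is disconnected into siloxyalkyne 19 and 3-benzyloxycyclobutenone 21. This removes a whole aromatic ring and leaves an acyclic alkyne with one stereocentre and a four-carbon partner. The alternative ways of attaching ring A (arylation of a C4 electrophile by a phloroglucinol ether) would set C4 under substrate control. The benzannulation instead lets C4 be set by a chiral catalyst beforehand and delivers ring A with one ortho oxygen free and the other silylated. The forward reaction must be regioselective in the ketene–alkyne step and must not disturb the C4–H centre.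

**Ynol ether and alkene.** Siloxyalkyne 19 goes back to terminal alkyne 16, silylalkyne 14 (Z), its E isomer 13, alcohol 12 and ketone 11 by functional-group changes only. The E-to-Z isomerisation is placed before the acetylide chemistry on purpose. In the Z isomer, allylic 1,3-strain holds C4–H in the plane of the alkene, orthogonal to the styrene π system. C4–H is then no longer allylically activated when the acetylide and ynolate are made, or when the cascade is heated. The alkene geometry is a spectator in the benzannulation.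

**C4 stereocentre.** Ketone 11 is cut at the C4–C(sp) bond into chalcone 9 and (triisopropylsilyl)acetylene 10. A catalytic asymmetric conjugate alkynylation sets C4 under ligand control, independent of the distant lower-unit centres, and the minor C4 epimer is a diastereomer that can be removed. Conjugate arylation of an enynone would add the hindered aryl group instead and risks 1,6-addition.

**Fragments.** Chalcone 9 is cut at C3–C4 (aldol condensation) into aldehyde 6 and acetophenone 8. Aldehyde 6 comes from bromide 4, and through 3 and 2 from (−)-epicatechin 1, which supplies both lower-unit stereocentres and fixes C8 by bromination. Acetophenone 8 comes from 3,4-dihydroxyacetophenone 7, and cyclobutenone 21 from 3-ethoxycyclobutenone 20 by alkoxy exchange.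

## Roads not taken

**Alternative 1:** The cut is the lower-unit C4–C4a bond of ring F. In the forward step BF3·OEt2 would activate the terminal epoxide of aryl ether A1, and lower-unit C4a would attack the CH2 terminus to give A2 with the lower-unit C3 hydroxyl unveiled.
- Merits: the upper unit, with its three stereocentres and its gallate, can come from natural epicatechin, so only two stereocentres have to be made. The two C3 hydroxyls are differentiated. The ring D precursor is a symmetric phloroglucinol diether, so no C6/C8 question arises. In stereochemical economy this road is better than the chosen one.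
- Weak points: the arene must attack the primary epoxide carbon (6-endo), whereas Lewis acid activation places charge on the secondary carbon and favours the 5-exo closure to a dihydrobenzofuran. Lower-unit C2 in A1 is a benzylic ether of an electron-rich ring next to an activated epoxide and can ionise. BF3 also meets the finished, acid-labile C4–aryl bond. Making A1 needs a clean SN2 etherification of a hindered phenol at that benzylic carbon.
- Comparison: the chosen plan pays for building C2, C3 and C4 anew. Against this it sets a ring closure (step 17) in which the electronically preferred site, benzylic C2, is also the one that gives the six-membered ring, and it never exposes the interflavan bond to a Lewis acid.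

**Alternative 2:** The cut is the lower-unit C3=C4 bond, made by ring-closing metathesis. The second-generation Grubbs catalyst would join the vinyl group on lower-unit C4a and the 1-methoxyvinyl group on lower-unit C2 of diene A3 to give 3-methoxy-2H-chromene A4.
- Merits: neutral conditions, unambiguous regiochemistry, and a chiral-pool upper unit. It is gentler than a pericyclic cascade near 95 °C and needs no strong base late.
- Weak points: a 1,1-disubstituted enol ether and a 2,6-disubstituted styrene are both reluctant metathesis partners, and the Fischer-type alkoxycarbene complexes that the enol ether forms with the catalyst are a sink. A4 must then be hydrolysed to a flavan-3-one whose C2–H lies between the carbonyl, the ring oxygen and an aryl group and can epimerise or ring-open. The cis alcohol depends on hydride face selection (LiBH(s-Bu)3). The benzylic ether stereocentre must still be made as in Alternative 1.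
- Comparison: the chosen plan is harsher in its key step and longer before it. Against this it ties C2 to C3 stereospecifically and passes through no epimerisable ketone.

**Alternative 3:** The cuts are O1–C2 and C3–C4 of ring C. Benzhydrol A5 would release ortho-quinone methide A7, which adds (Z)-styrylsilane A6 in a [4+2] cycloaddition to give 3-silylflavan A8. A Tamao–Fleming oxidation with retention would then give the C3 alcohol.
- Merits: by far the most convergent road. One step makes two bonds, ring C and all three upper-unit stereocentres, and the Z geometry translates into the 2,3-cis relationship. It is shorter than the chosen plan by roughly half a dozen steps.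
- Weak points: A7 is planar at C4, so the absolute sense of the cycloaddition rests only on the remote lower unit. A mixture of the wanted adduct and the diastereomer with the enantiomeric upper unit is likely. The 2,4-trans relationship needs the exo mode, whereas styrenes usually add endo. A Z-β-silylstyrene is a sluggish dienophile.
- Comparison: if face and endo/exo control were solved, for example by a chiral acid, this road would be superior. The chosen plan sets against its length that each stereochemical event is separately controlled: C4 by the [Rh(OAc)(C2H4)2]2/(S)-DTBM-SEGPHOS catalyst, C3 by (S,S)-(salen)MnCl reinforced by the substrate, and C2 by stereospecific inversion.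

Key step: step 14

Remarks on the chemistry:
- Abbreviations: Ep8 = (2R,3R)-5,7,3′,4′-tetra-O-benzyl-3-O-TBS-epicatechin-8-yl; Ar = 3,4-bis(benzyloxy)phenyl; Q = (Z)-3-Ar-1-(Ep8)prop-2-en-1-yl with C1 configured as the future 4R centre; TBS = tert-butyldimethylsilyl; TIPS = triisopropylsilyl. Plain flavan locants (O1, C2, C3, C4, C4a, C5–C8, C8a; rings A, C, B) refer to the upper unit; lower-unit atoms are named as such (rings D, F, E).
- Assumption: the sense of induction in steps 7 and 16 is assigned by analogy with the usual face selectivity of conjugate additions to E-enones catalysed by [Rh(OAc)(C2H4)2]2 with bisphosphines and of the epoxidation of cis-β-methylstyrene with (salen)MnCl catalysts; if a first run shows the opposite sense, the antipodal ligand is used.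
- Assumption: after desilylation in step 17 the two ortho oxygens of ring A are equivalent by the local symmetry of the ring, so closure through either gives the same compound; it is drawn through the oxygen set free in step 14.

Step 1
Reactants: 1 (−)-epicatechin
Product: 2 5,7,3′,4′-tetra-O-benzyl-(−)-epicatechin
Conditions: BnBr, K2CO3, DMF, 0 °C to rt
Reagents that add atoms: benzyl bromide, BrCc1ccccc1
Why: Williamson etherification; carbonate deprotonates only the four phenols, so the C3 alcohol stays free and no stereocentre is touched.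

Step 2
Reactants: 2 5,7,3′,4′-tetra-O-benzyl-(−)-epicatechin
Product: 3 8-bromo-5,7,3′,4′-tetra-O-benzylepicatechin
Conditions: NBS, CH2Cl2, −78 °C to rt
Reagents that add atoms: N-bromosuccinimide, O=C1CCC(=O)N1Br
Why: Electrophilic aromatic bromination of the trioxygenated ring; in 5,7-di-O-alkylflavans C8, flanked by the ring oxygen and one benzyloxy group, is attacked in preference to C6 between two benzyloxy groups, which fixes the later 4→8 regiochemistry.

Step 3
Reactants: 3 8-bromo-5,7,3′,4′-tetra-O-benzylepicatechin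
Product: 4 8-bromo-5,7,3′,4′-tetra-O-benzyl-3-O-TBS-epicatechin (Ep8–Br)
Conditions: TBSCl, imidazole, DMF, rt
Reagents that add atoms: tert-butyldimethylsilyl chloride, CC(C)(C)[Si](C)(C)Cl
Why: Silylation of the secondary alcohol; the TBS ether tolerates the organolithium, hydroxide, hydride and peracid steps that follow and is removed by fluoride in step 17.

Step 4
Reactants: 4 8-bromo-5,7,3′,4′-tetra-O-benzyl-3-O-TBS-epicatechin (Ep8–Br)
Product: 6 5,7,3′,4′-tetra-O-benzyl-3-O-TBS-epicatechin-8-carbaldehyde (Ep8–CHO), via 8-lithio arene 5 (not isolated)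
Conditions: n-BuLi, THF, −78 °C; DMF, −78 to 0 °C; aq. NH4Cl
Reagents that add atoms: N,N-dimethylformamide, CN(C)C=O
Why: Bromine–lithium exchange at −78 °C is faster than any deprotonation, and the aryllithium is formylated by DMF; benzyl and silyl ethers are inert.

Step 5
Reactants: 7 3,4-dihydroxyacetophenone
Product: 8 3,4-bis(benzyloxy)acetophenone
Conditions: BnBr, K2CO3, DMF, rt
Reagents that add atoms: benzyl bromide, BrCc1ccccc1
Why: Williamson etherification of both phenols; carbonate is too weak to enolise and alkylate the methyl ketone.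

Step 6
Reactants: 6 5,7,3′,4′-tetra-O-benzyl-3-O-TBS-epicatechin-8-carbaldehyde (Ep8–CHO); 8 3,4-bis(benzyloxy)acetophenone
Product: 9 (E)-1-Ar-3-(Ep8)prop-2-en-1-one
Conditions: KOH, EtOH/THF, rt
Reagents that add atoms: none
Why: Claisen–Schmidt condensation of a non-enolisable aldehyde with the acetophenone enolate; dehydration gives the conjugated E-enone, whose β-carbon is the future C4.

Step 7
Reactants: 9 (E)-1-Ar-3-(Ep8)prop-2-en-1-one; 10 (triisopropylsilyl)acetylene
Product: 11 (3S)-1-Ar-3-(Ep8)-5-(triisopropylsilyl)pent-4-yn-1-one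
Conditions: [Rh(OAc)(C2H4)2]2 (2.5 mol%), (S)-DTBM-SEGPHOS (6 mol%), 1,4-dioxane, 80 °C
Reagents that add atoms: none
Why: Asymmetric conjugate alkynylation of an enone catalysed by [Rh(OAc)(C2H4)2]2 and a chiral bisphosphine; the bulky silyl group suppresses alkyne dimerisation and the ligand chooses the enone face, so C4 is set under catalyst control, the lower-unit centres being too remote to interfere. The minor C4 epimer is a diastereomer and can be removed here.

Step 8
Reactants: 11 (3S)-1-Ar-3-(Ep8)-5-(triisopropylsilyl)pent-4-yn-1-one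
Product: 12 (3S)-1-Ar-3-(Ep8)-5-(triisopropylsilyl)pent-4-yn-1-ol (both C1 epimers)
Conditions: NaBH4, MeOH/THF, 0 °C
Reagents that add atoms: none
Why: Borohydride reduction of the aryl ketone; the carbinol configuration is irrelevant because the centre is removed in step 9.

Step 9
Reactants: 12 (3S)-1-Ar-3-(Ep8)-5-(triisopropylsilyl)pent-4-yn-1-ol
Product: 13 (1E,3S)-1-Ar-3-(Ep8)-5-(triisopropylsilyl)pent-1-en-4-yne
Conditions: Burgess reagent (methyl N-(triethylammoniosulfonyl)carbamate), toluene, 50 °C
Reagents that add atoms: none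
Why: Burgess dehydration by syn-elimination of the sulfamate; only the C2 hydrogens of the pentynol are available, so the conjugated E-styrene forms, and the neutral medium avoids both a long-lived benzylic cation and base at C3–H.

Step 10
Reactants: 13 (1E,3S)-1-Ar-3-(Ep8)-5-(triisopropylsilyl)pent-1-en-4-yne
Product: 14 (1Z,3S)-1-Ar-3-(Ep8)-5-(triisopropylsilyl)pent-1-en-4-yne
Conditions: fac-Ir(ppy)3 (ppy = 2-phenylpyridinato, 1 mol%), blue LEDs (450 nm), degassed THF, rt
Reagents that add atoms: none
Why: Photocatalytic contra-thermodynamic E-to-Z isomerisation of a styrene by triplet energy transfer; the twisted Z isomer has the higher triplet energy and accumulates, and an acyclic triplet relaxes by bond rotation, not by di-π-methane rearrangement. The Z geometry holds C3–H in the alkene plane and so protects this centre in steps 11–14.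

Step 11
Reactants: 14 (1Z,3S)-1-Ar-3-(Ep8)-5-(triisopropylsilyl)pent-1-en-4-yne
Product: 16 (3R,4Z)-5-Ar-3-(Ep8)pent-4-en-1-yne, via silver acetylide 15 (not isolated)
Conditions: AgF, MeOH/THF, rt, dark; then 1 M HCl, 0 °C
Reagents that add atoms: none
Why: AgF-mediated cleavage of the C(sp)–Si bond gives the silver acetylide, which dilute acid protonates; the medium is never basic, so the skipped enyne is not isomerised and the O-silyl ether survives (the descriptor changes from S to R only because the silyl group is lost).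

Step 12
Reactants: 16 (3R,4Z)-5-Ar-3-(Ep8)pent-4-en-1-yne
Product: 19 (3R,4Z)-5-Ar-3-(Ep8)-1-(triisopropylsilyloxy)pent-4-en-1-yne, via lithium acetylide 17 (not isolated), via lithium ynolate 18 (not isolated)
Conditions: n-BuLi (1.0 equiv), THF, −78 °C; LiOOt-Bu (from t-BuOOH and LiN(SiMe3)2), −78 to 0 °C; TIPSOTf, −78 °C
Reagents that add atoms: lithium tert-butyl peroxide, [Li]OOC(C)(C)C; triisopropylsilyl triflate, CC(C)[Si](C(C)C)(C(C)C)OS(=O)(=O)C(F)(F)F
Why: Oxidation of a lithium acetylide to the ynolate by lithium tert-butyl peroxide, then O-silylation, which the bulky silyl triflate favours over C-silylation. One equivalent of base at −78 °C removes only the acetylenic proton, and the Z geometry keeps C3–H out of conjugation with the styrene.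

Step 13
Reactants: 20 3-ethoxycyclobut-2-en-1-one
Product: 21 3-(benzyloxy)cyclobut-2-en-1-one
Conditions: BnOH, p-TsOH (cat.), benzene, 50 °C, reduced pressure (EtOH removed)
Reagents that add atoms: benzyl alcohol, OCc1ccccc1
Why: Acid-catalysed alkoxy exchange of a vinylogous ester by addition–elimination, driven by removal of ethanol; the benzyl group makes the future C7 ether cleavable in step 20.

Step 14
Reactants: 19 (3R,4Z)-5-Ar-3-(Ep8)-1-(triisopropylsilyloxy)pent-4-en-1-yne; 21 3-(benzyloxy)cyclobut-2-en-1-one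
Product: 26 5-(benzyloxy)-2-Q-3-(triisopropylsilyloxy)phenol, via vinylketene 22 (not isolated), via vinylcyclobutenone 23 (not isolated), via dienylketene 24 (not isolated), via cyclohexadienone 25 (not isolated)
Conditions: 21 (1.5 equiv), toluene, 95 °C, sealed tube, argon
Reagents that add atoms: none
Why: On heating, 21 undergoes 4π electrocyclic cleavage of its C1–C4 bond to vinylketene 22, and 22 is captured by ynol ether 19 in a [2+2] cycloaddition in which the nucleophilic alkyne carbon remote from oxygen, the one bearing C4, bonds to the ketene carbonyl carbon, giving cyclobutenone 23. A second 4π opening of 23 gives dienylketene 24, whose thermal disrotatory 6π electrocyclisation closes the six-membered ring A as dienone 25, and tautomerisation gives phenol 26. In ring A the former ketene carbonyl carbon is C8a with the free hydroxyl, the alkyne carbons are C4a and C5 (silyloxy), and the remaining cyclobutenone carbons are C6, C7 (benzyloxy) and C8, so the net new skeletal bonds are C4a–C8a and C5–C6. The closest known reaction is the Danheiser benzannulation of cyclobutenones with siloxyalkynes to resorcinol monosilyl ethers. No stereocentre is formed. The selectivity needed is the regiochemistry of the ketene–alkyne step, secured by the polarisation of the ynol ether, and chemoselectivity for the electron-rich alkyne over the Z-styrene, a much poorer ketenophile. The medium is neutral and aprotic and the Z geometry keeps C4–H in the alkene plane, so the C4 centre should survive. The excess of 21 offsets ketene dimerisation.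

Step 15
Reactants: 26 5-(benzyloxy)-2-Q-3-(triisopropylsilyloxy)phenol
Product: 27 [5-(benzyloxy)-2-Q-3-(triisopropylsilyloxy)phenoxy](tert-butyl)dimethylsilane
Conditions: TBSOTf, 2,6-lutidine, CH2Cl2, 0 °C
Reagents that add atoms: tert-butyldimethylsilyl triflate, CC(C)(C)[Si](C)(C)OS(=O)(=O)C(F)(F)F
Why: Silylation of the hindered phenol; it protects the electron-rich phenol from the oxidant of step 16, removes a hydroxyl that would direct oxygen to the wrong alkene face, and makes ring A the more shielding of the two aryl groups on C4.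

Step 16
Reactants: 27 [5-(benzyloxy)-2-Q-3-(triisopropylsilyloxy)phenoxy](tert-butyl)dimethylsilane
Product: 28 cis-epoxide of 27 (flavan numbering 2S,3R; used crude)
Conditions: (S,S)-(salen)MnCl (salen = N,N′-bis(3,5-di-tert-butylsalicylidene)-1,2-cyclohexanediaminate, 10 mol%), NMO, mCPBA, CH2Cl2, −78 °C
Reagents that add atoms: 3-chloroperbenzoic acid, OOC(=O)c1cccc(Cl)c1
Why: Jacobsen–Katsuki epoxidation of a cis-β-substituted styrene; the (S,S) catalyst is expected to give the (2S,3R) cis-epoxide by analogy with cis-β-methylstyrene. In the conformer fixed by allylic 1,3-strain (C4–H eclipsing the alkene) this is the face flanked by ring D, the other being shielded by ring A with its two ortho silyloxy groups, so catalyst and substrate should reinforce each other; low temperature and NMO protect the acid-labile epoxide.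

Step 17
Reactants: 28 cis-epoxide of 27
Product: 31 7,3′,4′-tri-O-benzylepicatechin-(4β→8)-5,7,3′,4′-tetra-O-benzylepicatechin, via epoxy resorcinol 29 (not isolated), via lower-unit 3-O-TBS flavan-3-ol 30 (not isolated)
Conditions: TBAF, AcOH, THF, 0 °C; then TBAF (excess), rt
Reagents that add atoms: none
Why: Buffered fluoride cleaves the aryl silyl ethers, and the liberated phenol, kept protonated by AcOH, opens the epoxide at benzylic C2 in an acid-assisted 6-endo SN2-like attack with inversion. This turns the cis-epoxide into the 2,3-cis flavan-3-ol with C3–O trans to the C4 aryl group; attack at C3 (5-exo) is disfavoured because charge develops at the p-alkoxybenzylic carbon. Excess fluoride then removes the lower-unit 3-O-TBS group.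

Step 18
Reactants: 31 7,3′,4′-tri-O-benzylepicatechin-(4β→8)-5,7,3′,4′-tetra-O-benzylepicatechin
Product: 32 5,7,3′,4′-tetra-O-benzylepicatechin-(4β→8)-5,7,3′,4′-tetra-O-benzylepicatechin (octa-O-benzylprocyanidin B2)
Conditions: BnBr, K2CO3, DMF, rt
Reagents that add atoms: benzyl bromide, BrCc1ccccc1
Why: Phenol-selective Williamson etherification; carbonate deprotonates the C5 phenol but neither secondary alcohol, which leaves exactly the two hydroxyls to be acylated.

Step 19
Reactants: 32 octa-O-benzylprocyanidin B2; 33 3,4,5-tris(benzyloxy)benzoic acid (first of the two equivalents incorporated)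
Product: 34 octa-O-benzylprocyanidin B2 3,3′-bis[3,4,5-tris(benzyloxy)benzoate]
Conditions: 33 (3 equiv in total), DCC (3 equiv), DMAP (1 equiv), CH2Cl2, rt
Reagents that add atoms: 3,4,5-tris(benzyloxy)benzoic acid (second equivalent of 33, for the other C3 hydroxyl), OC(=O)c1cc(OCc2ccccc2)c(OCc2ccccc2)c(OCc2ccccc2)c1
Why: Steglich esterification through the acylpyridinium ion; each molecule of 32 takes up two molecules of 33, one at the lower-unit and one at the more hindered upper-unit C3 hydroxyl, so acid and carbodiimide are used in excess to carry the second acylation to completion. No other nucleophilic group is present and no stereocentre is involved.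

Step 20
Reactants: 34 octa-O-benzylprocyanidin B2 3,3′-bis[3,4,5-tris(benzyloxy)benzoate]
Product: 35 3,3′-di-O-galloylprocyanidin B2
Conditions: H2 (1 atm), Pd(OH)2/C, THF/MeOH/H2O, rt
Reagents that add atoms: none
Why: Hydrogenolysis of all fourteen benzyl ethers under neutral conditions, which spares the gallate esters, the acid-labile C4–C8 bond and every stereocentre.

**Compound list**

1 | (−)-epicatechin | O[C@@H]1Cc2c(O)cc(O)cc2O[C@@H]1c1ccc(O)c(O)c1 | starting material
2 | 5,7,3′,4′-tetra-O-benzyl-(−)-epicatechin | O[C@@H]1Cc2c(OCc3ccccc3)cc(OCc3ccccc3)cc2O[C@@H]1c1ccc(OCc2ccccc2)c(OCc2ccccc2)c1 | intermediate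
3 | 8-bromo-5,7,3′,4′-tetra-O-benzylepicatechin | O[C@@H]1Cc2c(OCc3ccccc3)cc(OCc3ccccc3)c(Br)c2O[C@@H]1c1ccc(OCc2ccccc2)c(OCc2ccccc2)c1 | intermediate
4 | 8-bromo-5,7,3′,4′-tetra-O-benzyl-3-O-TBS-epicatechin (Ep8–Br) | CC(C)(C)[Si](C)(C)O[C@@H]1Cc2c(OCc3ccccc3)cc(OCc3ccccc3)c(Br)c2O[C@@H]1c1ccc(OCc2ccccc2)c(OCc2ccccc2)c1 | intermediate
5 | 8-lithio-5,7,3′,4′-tetra-O-benzyl-3-O-TBS-epicatechin (Ep8–Li) | CC(C)(C)[Si](C)(C)O[C@@H]1Cc2c(OCc3ccccc3)cc(OCc3ccccc3)c([Li])c2O[C@@H]1c1ccc(OCc2ccccc2)c(OCc2ccccc2)c1 | intermediate (not isolated)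
6 | 5,7,3′,4′-tetra-O-benzyl-3-O-TBS-epicatechin-8-carbaldehyde (Ep8–CHO) | CC(C)(C)[Si](C)(C)O[C@@H]1Cc2c(OCc3ccccc3)cc(OCc3ccccc3)c(C=O)c2O[C@@H]1c1ccc(OCc2ccccc2)c(OCc2ccccc2)c1 | intermediate
7 | 3,4-dihydroxyacetophenone | CC(=O)c1ccc(O)c(O)c1 | starting material
8 | 3,4-bis(benzyloxy)acetophenone | CC(=O)c1ccc(OCc2ccccc2)c(OCc2ccccc2)c1 | intermediate
9 | (E)-1-Ar-3-(Ep8)prop-2-en-1-one (chalcone) | O=C(/C=C/c2c(OCc4ccccc4)cc(OCc4ccccc4)c3c2O[C@H](c4ccc(OCc5ccccc5)c(OCc5ccccc5)c4)[C@H](O[Si](C)(C)C(C)(C)C)C3)c1ccc(OCc2ccccc2)c(OCc2ccccc2)c1 | intermediate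
10 | (triisopropylsilyl)acetylene | C#C[Si](C(C)C)(C(C)C)C(C)C | starting material
11 | (3S)-1-Ar-3-(Ep8)-5-(triisopropylsilyl)pent-4-yn-1-one | CC(C)[Si](C(C)C)(C(C)C)C#C[C@H](c2c(OCc4ccccc4)cc(OCc4ccccc4)c3c2O[C@H](c4ccc(OCc5ccccc5)c(OCc5ccccc5)c4)[C@H](O[Si](C)(C)C(C)(C)C)C3)CC(=O)c1ccc(OCc2ccccc2)c(OCc2ccccc2)c1 | intermediate
12 | (3S)-1-Ar-3-(Ep8)-5-(triisopropylsilyl)pent-4-yn-1-ol, both C1 epimers | CC(C)[Si](C(C)C)(C(C)C)C#C[C@H](c2c(OCc4ccccc4)cc(OCc4ccccc4)c3c2O[C@H](c4ccc(OCc5ccccc5)c(OCc5ccccc5)c4)[C@H](O[Si](C)(C)C(C)(C)C)C3)CC(O)c1ccc(OCc2ccccc2)c(OCc2ccccc2)c1 | intermediate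
13 | (1E,3S)-1-Ar-3-(Ep8)-5-(triisopropylsilyl)pent-1-en-4-yne | CC(C)[Si](C(C)C)(C(C)C)C#C[C@H](c2c(OCc4ccccc4)cc(OCc4ccccc4)c3c2O[C@H](c4ccc(OCc5ccccc5)c(OCc5ccccc5)c4)[C@H](O[Si](C)(C)C(C)(C)C)C3)/C=C/c1ccc(OCc2ccccc2)c(OCc2ccccc2)c1 | intermediate
14 | (1Z,3S)-1-Ar-3-(Ep8)-5-(triisopropylsilyl)pent-1-en-4-yne | CC(C)[Si](C(C)C)(C(C)C)C#C[C@H](c2c(OCc4ccccc4)cc(OCc4ccccc4)c3c2O[C@H](c4ccc(OCc5ccccc5)c(OCc5ccccc5)c4)[C@H](O[Si](C)(C)C(C)(C)C)C3)/C=C\c1ccc(OCc2ccccc2)c(OCc2ccccc2)c1 | intermediate
15 | silver acetylide of 16 | [Ag]C#C[C@H](c2c(OCc4ccccc4)cc(OCc4ccccc4)c3c2O[C@H](c4ccc(OCc5ccccc5)c(OCc5ccccc5)c4)[C@H](O[Si](C)(C)C(C)(C)C)C3)/C=C\c1ccc(OCc2ccccc2)c(OCc2ccccc2)c1 | intermediate (not isolated)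
16 | (3R,4Z)-5-Ar-3-(Ep8)pent-4-en-1-yne | C#C[C@H](c2c(OCc4ccccc4)cc(OCc4ccccc4)c3c2O[C@H](c4ccc(OCc5ccccc5)c(OCc5ccccc5)c4)[C@H](O[Si](C)(C)C(C)(C)C)C3)/C=C\c1ccc(OCc2ccccc2)c(OCc2ccccc2)c1 | intermediate
17 | lithium acetylide of 16 | [Li]C#C[C@H](c2c(OCc4ccccc4)cc(OCc4ccccc4)c3c2O[C@H](c4ccc(OCc5ccccc5)c(OCc5ccccc5)c4)[C@H](O[Si](C)(C)C(C)(C)C)C3)/C=C\c1ccc(OCc2ccccc2)c(OCc2ccccc2)c1 | intermediate (not isolated)
18 | lithium (4Z)-5-Ar-3-(Ep8)pent-4-en-1-yn-1-olate (ynolate, C3 as in 16) | [Li]OC#C[C@H](c2c(OCc4ccccc4)cc(OCc4ccccc4)c3c2O[C@H](c4ccc(OCc5ccccc5)c(OCc5ccccc5)c4)[C@H](O[Si](C)(C)C(C)(C)C)C3)/C=C\c1ccc(OCc2ccccc2)c(OCc2ccccc2)c1 | intermediate (not isolated)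
19 | (3R,4Z)-5-Ar-3-(Ep8)-1-(triisopropylsilyloxy)pent-4-en-1-yne | CC(C)[Si](C(C)C)(C(C)C)OC#C[C@H](c2c(OCc4ccccc4)cc(OCc4ccccc4)c3c2O[C@H](c4ccc(OCc5ccccc5)c(OCc5ccccc5)c4)[C@H](O[Si](C)(C)C(C)(C)C)C3)/C=C\c1ccc(OCc2ccccc2)c(OCc2ccccc2)c1 | intermediate
20 | 3-ethoxycyclobut-2-en-1-one | CCOC1=CC(=O)C1 | starting material
21 | 3-(benzyloxy)cyclobut-2-en-1-one | O=C1C=C(OCc2ccccc2)C1 | intermediate
22 | 3-(benzyloxy)buta-1,3-dien-1-one (vinylketene) | C=C(OCc1ccccc1)C=C=O | intermediate (not isolated)
23 | 4-[1-(benzyloxy)ethenyl]-2-Q-3-(triisopropylsilyloxy)cyclobut-2-en-1-one, both ring C4 epimers | C=C(OCc8ccccc8)C1C(=O)C([C@H](c2c(OCc4ccccc4)cc(OCc4ccccc4)c3c2O[C@H](c4ccc(OCc5ccccc5)c(OCc5ccccc5)c4)[C@H](O[Si](C)(C)C(C)(C)C)C3)/C=C\c6ccc(OCc7ccccc7)c(OCc7ccccc7)c6)=C1O[Si](C(C)C)(C(C)C)C(C)C | intermediate (not isolated)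
24 | (3E)-5-(benzyloxy)-2-Q-3-(triisopropylsilyloxy)hexa-1,3,5-trien-1-one (dienylketene; ketene carbon C2 and the C5 vinyl group cis across C3=C4) | O=C=C([C@H](c2c(OCc4ccccc4)cc(OCc4ccccc4)c3c2O[C@H](c4ccc(OCc5ccccc5)c(OCc5ccccc5)c4)[C@H](O[Si](C)(C)C(C)(C)C)C3)/C=C\c1ccc(OCc2ccccc2)c(OCc2ccccc2)c1)/C(O[Si](C(C)C)(C(C)C)C(C)C)=C\C(OCc1ccccc1)=C | intermediate (not isolated)
25 | 5-(benzyloxy)-2-Q-3-(triisopropylsilyloxy)cyclohexa-2,4-dien-1-one | O=C1CC(OCc8ccccc8)=CC(O[Si](C(C)C)(C(C)C)C(C)C)=C1[C@H](c2c(OCc4ccccc4)cc(OCc4ccccc4)c3c2O[C@H](c4ccc(OCc5ccccc5)c(OCc5ccccc5)c4)[C@H](O[Si](C)(C)C(C)(C)C)C3)/C=C\c1ccc(OCc2ccccc2)c(OCc2ccccc2)c1 | intermediate (not isolated)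
26 | 5-(benzyloxy)-2-Q-3-(triisopropylsilyloxy)phenol | Oc1cc(OCc2ccccc2)cc(O[Si](C(C)C)(C(C)C)C(C)C)c1[C@H](c2c(OCc4ccccc4)cc(OCc4ccccc4)c3c2O[C@H](c4ccc(OCc5ccccc5)c(OCc5ccccc5)c4)[C@H](O[Si](C)(C)C(C)(C)C)C3)/C=C\c1ccc(OCc2ccccc2)c(OCc2ccccc2)c1 | intermediate
27 | [5-(benzyloxy)-2-Q-3-(triisopropylsilyloxy)phenoxy](tert-butyl)dimethylsilane | CC(C)(C)[Si](C)(C)Oc1cc(OCc2ccccc2)cc(O[Si](C(C)C)(C(C)C)C(C)C)c1[C@H](c2c(OCc4ccccc4)cc(OCc4ccccc4)c3c2O[C@H](c4ccc(OCc5ccccc5)c(OCc5ccccc5)c4)[C@H](O[Si](C)(C)C(C)(C)C)C3)/C=C\c1ccc(OCc2ccccc2)c(OCc2ccccc2)c1 | intermediate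
28 | cis-epoxide of 27 (benzylic carbon S, the other epoxide carbon R; C4 as in 35) | CC(C)(C)[Si](C)(C)Oc1cc(OCc2ccccc2)cc(O[Si](C(C)C)(C(C)C)C(C)C)c1[C@H](c2c(OCc4ccccc4)cc(OCc4ccccc4)c3c2O[C@H](c4ccc(OCc5ccccc5)c(OCc5ccccc5)c4)[C@H](O[Si](C)(C)C(C)(C)C)C3)[C@H]6O[C@H]6c1ccc(OCc2ccccc2)c(OCc2ccccc2)c1 | intermediate
29 | epoxy resorcinol: 28 with both aryl silyl ethers cleaved | Oc1cc(OCc2ccccc2)cc(O)c1[C@H](c2c(OCc4ccccc4)cc(OCc4ccccc4)c3c2O[C@H](c4ccc(OCc5ccccc5)c(OCc5ccccc5)c4)[C@H](O[Si](C)(C)C(C)(C)C)C3)[C@H]6O[C@H]6c1ccc(OCc2ccccc2)c(OCc2ccccc2)c1 | intermediate (not isolated)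
30 | 7,3′,4′-tri-O-benzylepicatechin-(4β→8)-5,7,3′,4′-tetra-O-benzyl-3-O-TBS-epicatechin | O[C@@H]1[C@@H](c2c(OCc4ccccc4)cc(OCc4ccccc4)c3c2O[C@H](c4ccc(OCc5ccccc5)c(OCc5ccccc5)c4)[C@H](O[Si](C)(C)C(C)(C)C)C3)c2c(O)cc(OCc3ccccc3)cc2O[C@@H]1c1ccc(OCc2ccccc2)c(OCc2ccccc2)c1 | intermediate (not isolated)
31 | 7,3′,4′-tri-O-benzylepicatechin-(4β→8)-5,7,3′,4′-tetra-O-benzylepicatechin | O[C@@H]1[C@@H](c2c(OCc4ccccc4)cc(OCc4ccccc4)c3c2O[C@H](c4ccc(OCc5ccccc5)c(OCc5ccccc5)c4)[C@H](O)C3)c2c(O)cc(OCc3ccccc3)cc2O[C@@H]1c1ccc(OCc2ccccc2)c(OCc2ccccc2)c1 | intermediate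
32 | 5,7,3′,4′-tetra-O-benzylepicatechin-(4β→8)-5,7,3′,4′-tetra-O-benzylepicatechin (octa-O-benzylprocyanidin B2) | O[C@@H]1[C@@H](c2c(OCc4ccccc4)cc(OCc4ccccc4)c3c2O[C@H](c4ccc(OCc5ccccc5)c(OCc5ccccc5)c4)[C@H](O)C3)c2c(OCc3ccccc3)cc(OCc3ccccc3)cc2O[C@@H]1c1ccc(OCc2ccccc2)c(OCc2ccccc2)c1 | intermediate
33 | 3,4,5-tris(benzyloxy)benzoic acid | OC(=O)c1cc(OCc2ccccc2)c(OCc2ccccc2)c(OCc2ccccc2)c1 | starting material
34 | octa-O-benzylprocyanidin B2 3,3′-bis[3,4,5-tris(benzyloxy)benzoate] | O=C(O[C@@H]1[C@@H](c2c(OCc4ccccc4)cc(OCc4ccccc4)c3c2O[C@H](c4ccc(OCc5ccccc5)c(OCc5ccccc5)c4)[C@H](OC(=O)c4cc(OCc5ccccc5)c(OCc5ccccc5)c(OCc5ccccc5)c4)C3)c2c(OCc3ccccc3)cc(OCc3ccccc3)cc2O[C@@H]1c1ccc(OCc2ccccc2)c(OCc2ccccc2)c1)c1cc(OCc2ccccc2)c(OCc2ccccc2)c(OCc2ccccc2)c1 | intermediate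
35 | 3,3′-di-O-galloylprocyanidin B2 | O=C(O[C@@H]1[C@@H](c2c(O)cc(O)c3c2O[C@H](c2ccc(O)c(O)c2)[C@H](OC(=O)c2cc(O)c(O)c(O)c2)C3)c2c(O)cc(O)cc2O[C@@H]1c1ccc(O)c(O)c1)c1cc(O)c(O)c(O)c1 | target

**Step count and least certain steps**

Total: 20 steps. Longest linear sequence: 18 steps from 1 (steps 1–4, 6–12, 14–20); steps 5 and 13 prepare the side fragments 8 and 21.

**Step 14 (key step).** The alkoxy donor stabilises cyclobutenone 21, so its ring opening may be too slow at temperatures that 19 tolerates. Dimerisation of the vinylketene or a thermal silyl shift in the ynol ether could then outrun the cycloaddition at the hindered alkyne. The fallback sets out from 19 and comes back at 26; it changes the ketene source, not the bonds formed. Ethyl (E)-3-ethoxybut-2-enoate is converted by acid-catalysed alkoxy exchange with benzyl alcohol into ethyl (E)-3-(benzyloxy)but-2-enoate F2. Saponification with LiOH gives (E)-3-(benzyloxy)but-2-enoic acid F3, and oxalyl chloride gives (E)-3-(benzyloxy)but-2-enoyl chloride F4. Slow addition of F4 to 19 and Et3N in toluene at room temperature releases vinylketene 22 by 1,4-dehydrochlorination in the presence of the alkyne. The cycloaddition to 23 then proceeds without heat, and warming to 80 °C carries 23 through 24 and 25 to 26.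

**Step 7.** The β-carbon of 9 carries a 2,6-dioxygenated, electron-releasing aryl group, so insertion of the enone into the Rh–C(alkynyl) bond may be slow. Dimerisation of 10 could then take over, or face selectivity could erode at the temperature needed. The fallback sets out from 9 and 10 and comes back at 11. Alkyne 10 is lithiated with n-BuLi and treated with B(OiPr)3 and then ethereal HCl to give diisopropyl [(triisopropylsilyl)ethynyl]boronate F1. F1 adds to 9 in CH2Cl2 with 20 mol% of 3,3′-diiodo-1,1′-bi-2-naphthol, through a closed six-membered boronate transition state; the catalyst antipode is chosen to give 11. No transition metal is involved, and the enone need only reach its s-cis conformation.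

**Step 16.** Oxygen transfer from the oxo complex formed from (S,S)-(salen)MnCl may become stepwise. Rotation about C2–C3 in the benzylic radical would then give the trans-epoxide and, after ring closure, the 2,3-trans flavan. The bulky catalyst may also approach the crowded Z-alkene only slowly. The fallback sets out from 27 and comes back at 30, and through it at 31; it replaces the epoxide by a diol. Concerted syn-dihydroxylation of 27 (K2OsO2(OH)4 cat., NMO, acetone/H2O) on the same, less shielded face gives the erythro-diol of 27 F5. K2CO3 in MeOH then cleaves the two aryl silyl ethers to the erythro-diol resorcinol F6. A Mitsunobu closure (PPh3, DIAD, THF) joins a ring A phenol to the benzylic C2 with inversion, the benzylic hydroxyl being the one more readily activated and displaced, and gives 30, which fluoride converts into 31 as in step 17.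

**Step 17.** If desilylation outruns protonation, the free phenoxide may attack C3 in the 5-exo mode and give a dihydrobenzofuran. The benzylic C2–O bond may also ionise before the phenol is free, which would erase the inversion. The fallback sets out from 26 and comes back at 31; it keeps the nucleophile in place from the start. Phenol 26 is epoxidised directly under the conditions of step 16. The neutral phenol is then present when the epoxide forms and closes ring C at once in the acid-assisted 6-endo mode. This gives 7,3′,4′-tri-O-benzyl-5-O-TIPS-epicatechin-(4β→8)-5,7,3′,4′-tetra-O-benzyl-3-O-TBS-epicatechin F7, which TBAF in THF converts into 31. The price is an unprotected electron-rich phenol beside the oxidant and face selectivity that rests on the catalyst alone.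

## Further compounds

F1 | step 7 | diisopropyl [(triisopropylsilyl)ethynyl]boronate | CC(C)OB(OC(C)C)C#C[Si](C(C)C)(C(C)C)C(C)C
F2 | step 14 | ethyl (E)-3-(benzyloxy)but-2-enoate | CCOC(=O)/C=C(\C)OCc1ccccc1
F3 | step 14 | (E)-3-(benzyloxy)but-2-enoic acid | OC(=O)/C=C(\C)OCc1ccccc1
F4 | step 14 | (E)-3-(benzyloxy)but-2-enoyl chloride | ClC(=O)/C=C(\C)OCc1ccccc1
F5 | step 16 | erythro-diol of 27 (flavan numbering 2S,3R; ring A bis-silyl ether) | CC(C)(C)[Si](C)(C)Oc1cc(OCc2ccccc2)cc(O[Si](C(C)C)(C(C)C)C(C)C)c1[C@H](c2c(OCc4ccccc4)cc(OCc4ccccc4)c3c2O[C@H](c4ccc(OCc5ccccc5)c(OCc5ccccc5)c4)[C@H](O[Si](C)(C)C(C)(C)C)C3)[C@@H](O)[C@@H](O)c1ccc(OCc2ccccc2)c(OCc2ccccc2)c1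
F6 | step 16 | erythro-diol resorcinol (F5 with both aryl silyl ethers cleaved) | Oc1cc(OCc2ccccc2)cc(O)c1[C@H](c2c(OCc4ccccc4)cc(OCc4ccccc4)c3c2O[C@H](c4ccc(OCc5ccccc5)c(OCc5ccccc5)c4)[C@H](O[Si](C)(C)C(C)(C)C)C3)[C@@H](O)[C@@H](O)c1ccc(OCc2ccccc2)c(OCc2ccccc2)c1
F7 | step 17 | 7,3′,4′-tri-O-benzyl-5-O-TIPS-epicatechin-(4β→8)-5,7,3′,4′-tetra-O-benzyl-3-O-TBS-epicatechin | O[C@@H]1[C@@H](c2c(OCc4ccccc4)cc(OCc4ccccc4)c3c2O[C@H](c4ccc(OCc5ccccc5)c(OCc5ccccc5)c4)[C@H](O[Si](C)(C)C(C)(C)C)C3)c2c(O[Si](C(C)C)(C(C)C)C(C)C)cc(OCc3ccccc3)cc2O[C@@H]1c1ccc(OCc2ccccc2)c(OCc2ccccc2)c1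
A1 | alternative 1 | perbenzylated epicatechin 3-O-gallate carrying at C4 a 2,4-dibenzyloxy-6-[(1R)-1-Ar-1-(oxiran-2-yl)methoxy]phenyl group (epoxide precursor) | O=C(O[C@@H]1[C@@H](c2c(OCc4ccccc4)cc(OCc4ccccc4)cc2O[C@H](c4ccc(OCc5ccccc5)c(OCc5ccccc5)c4)[C@H]3CO3)c2c(OCc3ccccc3)cc(OCc3ccccc3)cc2O[C@@H]1c1ccc(OCc2ccccc2)c(OCc2ccccc2)c1)c1cc(OCc2ccccc2)c(OCc2ccccc2)c(OCc2ccccc2)c1
A2 | alternative 1 | perbenzylated 3-O-galloylprocyanidin B2 with free lower-unit C3 hydroxyl | O=C(O[C@@H]1[C@@H](c2c(OCc4ccccc4)cc(OCc4ccccc4)c3c2O[C@H](c4ccc(OCc5ccccc5)c(OCc5ccccc5)c4)[C@H](O)C3)c2c(OCc3ccccc3)cc(OCc3ccccc3)cc2O[C@@H]1c1ccc(OCc2ccccc2)c(OCc2ccccc2)c1)c1cc(OCc2ccccc2)c(OCc2ccccc2)c(OCc2ccccc2)c1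
A3 | alternative 2 | diene: upper unit O3-TBS; ring D with vinyl on lower-unit C4a and 1-Ar-2-methoxyallyl ether on lower-unit O1 | CC(C)(C)[Si](C)(C)O[C@@H]1[C@@H](c2c(OCc4ccccc4)cc(OCc4ccccc4)c(C=C)c2O[C@H](c4ccc(OCc5ccccc5)c(OCc5ccccc5)c4)C(OC)=C)c2c(OCc3ccccc3)cc(OCc3ccccc3)cc2O[C@@H]1c1ccc(OCc2ccccc2)c(OCc2ccccc2)c1
A4 | alternative 2 | dimer whose lower unit is the 3-methoxy-2H-chromene, upper unit O3-TBS | CC(C)(C)[Si](C)(C)O[C@@H]1[C@@H](c2c(OCc4ccccc4)cc(OCc4ccccc4)c3c2O[C@H](c4ccc(OCc5ccccc5)c(OCc5ccccc5)c4)C(OC)=C3)c2c(OCc3ccccc3)cc(OCc3ccccc3)cc2O[C@@H]1c1ccc(OCc2ccccc2)c(OCc2ccccc2)c1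
A5 | alternative 3 | 3,5-bis(benzyloxy)-2-[hydroxy(Ep8)methyl]phenol (benzhydrol, carbinol epimers) | Oc1cc(OCc2ccccc2)cc(OCc2ccccc2)c1C(O)c2c(OCc4ccccc4)cc(OCc4ccccc4)c3c2O[C@H](c4ccc(OCc5ccccc5)c(OCc5ccccc5)c4)[C@H](O[Si](C)(C)C(C)(C)C)C3
A6 | alternative 3 | benzyl[(Z)-2-Ar-ethenyl]dimethylsilane | C[Si](C)(Cc1ccccc1)/C=C\c1ccc(OCc2ccccc2)c(OCc2ccccc2)c1
A7 | alternative 3 | 3,5-bis(benzyloxy)-6-[(Ep8)methylidene]cyclohexa-2,4-dien-1-one (ortho-quinone methide) | O=C1C=C(OCc2ccccc2)C=C(OCc2ccccc2)C1=Cc2c(OCc4ccccc4)cc(OCc4ccccc4)c3c2O[C@H](c4ccc(OCc5ccccc5)c(OCc5ccccc5)c4)[C@H](O[Si](C)(C)C(C)(C)C)C3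
A8 | alternative 3 | 4β-(Ep8)-3α-(benzyldimethylsilyl)-5,7,3′,4′-tetra-O-benzylflavan (2,3-cis-3,4-trans) | C[Si](C)(Cc1ccccc1)[C@@H]1[C@@H](c2c(OCc4ccccc4)cc(OCc4ccccc4)c3c2O[C@H](c4ccc(OCc5ccccc5)c(OCc5ccccc5)c4)[C@H](O[Si](C)(C)C(C)(C)C)C3)c2c(OCc3ccccc3)cc(OCc3ccccc3)cc2O[C@@H]1c1ccc(OCc2ccccc2)c(OCc2ccccc2)c1
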